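## The problem

Gardenin E (11) is a flavone: benzene ring A is fused to the 4-pyranone ring C, which carries aryl ring B at C2. It has no stereocentre, so the whole task is the placement and differentiation of seven oxygen substituents. Ring A is hexasubstituted, with a free hydroxyl at C5 and methyl ethers at C6, C7 and C8. Ring B has free hydroxyls at C3′ and C5′ on either side of the C4′ methyl ether. Three phenols must therefore end up free beside four methyl ethers, and the crowded central ethers (C6, C7, C4′) are the ones Lewis acids attack most readily after the peri C5 ether, so a late global demethylation cannot sort them. A fully oxygenated ring A building block is a hexasubstituted benzene that would have to be made, whereas the 5,6,7-trioxygenated pattern comes directly from commercial 3,4,5-trimethoxyphenol (1). The pyranone opens in hot alkali, the free phenols are easily over-oxidised, and the masks on ring B must come off without touching any methyl ether. The feature exploited is that in a 5-hydroxy-6,7-dimethoxyflavone C8 is the only ring A carbon still bearing hydrogen and lies para to the C5 hydroxyl, so two-electron oxidation of that phenol puts positive charge exactly where the missing oxygen belongs.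

## Retrosynthesis

**11 from 9.** The last operation should only unmask ring B. Cutting the two acyl–oxygen bonds leads to bis(pivalate) 9. Esters are preferred to ethers here for two reasons: mild base-mediated methanolysis removes them without touching a methyl ether or the pyranone, and they make ring B electron-poor, which the oxidation two steps earlier needs. The forward step asks only that the flavone tolerate carbonate in an alcohol at room temperature.

**9 from 10.** The C8 methyl ether of 9 is traced to quinone monoketal 10, which has one more methoxyl and two fewer electrons. A one-stage para-methoxylation cannot be stopped at 9, because 9 is a 4-methoxyphenol and is oxidised more easily than its precursor. The over-oxidised ketal is therefore the realistic intermediate, and a mild two-electron reduction with loss of one methoxyl returns the aromatic ring. The reduction must be faster than ketal hydrolysis, otherwise the C8 methyl group is lost.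

**10 from 8.** This is the key cut: both C8–O bonds are removed, giving the 5-hydroxy-6,7-dimethoxyflavone 8 with hydrogen at C8. The neighbouring options were weighed against it:
- Persulfate hydroxylation needs aqueous alkali, which ring B esters would not survive, and leaves a hydroquinone that still has to be methylated selectively.
- Halogenation followed by copper-mediated methoxylation is two steps and ends in hot methoxide.
- Anodic methoxylation delivers the oxygen and its methyl group together in a neutral, buffered medium.

The precursor is much simpler, since its ring A pattern is bought with 1. The forward reaction must oxidise ring A only and add the nucleophile at C8 only.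

**8 from 7, and 7 from 6.** The pivalates are put on the two ring B phenols of triol 7; the chelated, flanked C5 hydroxyl should stay free. Triol 7 comes from the benzyl-protected 5,6,7-trimethoxyflavone 6 by one Lewis-acid treatment that cleaves both benzyl ethers and the peri C5 methyl ether. Benzyl ethers are needed earlier because the flavone is assembled with strong base, which esters would not survive. Carrying the benzyl ethers through the electrolysis would save one step, but a trialkoxyaryl ring with benzylic C–H bonds lies too close in oxidation potential to ring A, so the exchange is accepted.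

**6 from 5.** The O1–C2 bond is cut, giving the o-hydroxyaryl 1,3-diketone 5. Acid-catalysed cyclodehydration of such diketones is the standard closure of ring C and sets the flavone oxidation level directly, unlike a chalcone route, which needs a further oxidation.

**5 from 2 and 4.** The bond between the methylene carbon and the ring B acyl carbon (the future C3–C2 bond) is cut. This gives methyl ketone 2 and ester 4, joined by a crossed Claisen condensation. The acid chloride version (O-acylation, then Baker–Venkataraman shift) would need saponification and chlorination of 4 first; using 4 as it comes from the benzylation saves two steps. The forward step needs a base strong enough to form the phenoxide–enolate dianion and to deprotonate the product.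

**2 from 1, and 4 from 3.** Ketone 2 arises by C-acetylation of 1 ortho to the hydroxyl; the para position is blocked and the two ortho positions are equivalent, so only one product is possible. Ester 4 arises by exhaustive benzylation of commercial 3,5-dihydroxy-4-methoxybenzoic acid (3).

## Roads not taken

**Alternative 1:** Carbonylative annulation.
- Cut: C4a–C4, C4–C3 and O1–C2 in one operation.
- Forward step: the iodoresorcinol 2-iodo-4,5,6-trimethoxybenzene-1,3-diol A1 and the arylacetylene 1,3-bis(benzyloxy)-5-ethynyl-2-methoxybenzene A2 are joined under CO with PdCl2(PPh3)2 and Et2NH. The ynone formed from A1, carbon monoxide and A2 closes 6-endo to the flavone 2-[3,5-bis(benzyloxy)-4-methoxyphenyl]-5-hydroxy-6,7,8-trimethoxy-4H-chromen-4-one A3. Hydrogenolysis of the two benzyl ethers of A3 then gives 11.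
- Merits: it is the most convergent plan. Because A1 is symmetric, either hydroxyl may close and the other becomes the C5 hydroxyl. Every ring A oxygen of A3 is already in its final state, and there is no redox detour at C8. Alkyne A2 carries ring B with the same benzyl masks that the chosen route uses.
- Weak points: A1 is a hexasubstituted, air-sensitive iodoresorcinol that is not a catalogue compound, and the polyoxygenated ring behind it must itself be built over several steps. Oxidative addition of a di-ortho-substituted, very electron-rich C–I bond to zerovalent palladium is slow, so direct non-carbonylative coupling of A1 with A2 (leading to a benzofuran) and protodeiodination compete. Ring closure can also go 5-exo to an aurone instead of 6-endo to A3.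
- Comparison: counted from A1 and A2 this road is shorter than the chosen one and needs only one kind of protecting group. The chosen plan sets against it that both aromatic building blocks are bought and that the hexasubstituted ring is created only at the last C–O bond-forming stage.

**Alternative 2:** Squarate ring expansion.
- Cut: ring A is dismantled into a squaric diester (C5–C8) and a pyranone (C4a, C8a).
- Forward step: thermolysis of the cyclobutenone 4-hydroxy-2,3-dimethoxy-4-{6-[3,5-bis(benzyloxy)-4-methoxyphenyl]-4-oxo-4H-pyran-3-yl}cyclobut-2-en-1-one A4 opens the four-membered ring to a vinylketene. Its ketene carbon closes onto the free pyranone carbon and, after tautomerisation, gives the hydroquinone 2-[3,5-bis(benzyloxy)-4-methoxyphenyl]-5,8-dihydroxy-6,7-dimethoxy-4H-chromen-4-one A5. Selective methylation of the non-chelated C8 hydroxyl of A5 and hydrogenolysis would follow.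
- Merits: all four ring A oxygens are placed without ambiguity, and chelation differentiates the two hydroquinone hydroxyls of A5.
- Weak points: A4 needs a pyranone metallated next to its carbonyl while the adjacent position is unsubstituted and the ring is a Michael acceptor. The parent aryl pyranone is itself a multistep target. A5 is an air-sensitive hydroquinone and still needs two more steps.
- Comparison: this road builds the ring A carbons that the chosen plan buys. Its only advantage is that the C8 oxygen arrives without oxidising a finished flavone. It is clearly longer and rests on the least secure organometallic step of all four plans.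

**Alternative 3:** Aryne insertion.
- Cut: O1–C8a, C4–C4a and O1–C2.
- Forward step: CsF unmasks the symmetric aryne from the silyl triflate 2,3,4,5-tetramethoxy-6-(trimethylsilyl)phenyl trifluoromethanesulfonate A6. The carboxylate of the propiolic acid 3-[3,5-bis(benzyloxy)-4-methoxyphenyl]prop-2-ynoic acid A7 adds to it, the aryl anion takes the acyl group, and the phenoxide closes onto the ynone to give the flavone 2-[3,5-bis(benzyloxy)-4-methoxyphenyl]-5,6,7,8-tetramethoxy-4H-chromen-4-one A8. One Lewis-acid step on A8 (peri demethylation and debenzylation) would give 11.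
- Merits: the symmetric aryne from A6 removes any regiochemical question, and A8 is a single operation from the target. In convergence and in steps after the fragments A6 and A7, this road is at least as good as the chosen one.
- Weak points: A6 is again a hexasubstituted benzene that needs a multistep preparation. Arynes and carboxylic acids tend to stop at the aryl ester unless acyl transfer outruns proton transfer. An aryne flanked by two methoxyls is hindered and electronically perturbed. Acid A7 can decarboxylate or add to the aryne through its triple bond.
- Comparison: the chosen plan sets against it commercial ring precursors, a key step whose site is dictated by the single free position of ring A, and conventional chemistry everywhere else.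

Key step: step 7

Remark: compound 9 occurs twice, as a transient of the electrolysis in step 7 and as the isolated product of step 8; it keeps one number.

## Route

Step 1
Reactants: 1 3,4,5-trimethoxyphenol
Product: 2 1-(6-hydroxy-2,3,4-trimethoxyphenyl)ethan-1-one
Conditions: AcOH, BF3·OEt2, 85 °C; then aq. NaOAc
Reagents that add atoms: acetic acid, CC(=O)O
Why: Friedel–Crafts (Nencki-type) C-acetylation ortho to the phenol, driven by the boron chelate of the o-hydroxyaryl ketone; the para position is blocked and the two ortho positions are equivalent, so a single isomer should form.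

Step 2
Reactants: 3 3,5-dihydroxy-4-methoxybenzoic acid
Product: 4 benzyl 3,5-bis(benzyloxy)-4-methoxybenzoate
Conditions: BnBr (3.3 equiv), K2CO3, DMF, 60 °C
Reagents that add atoms: benzyl bromide, BrCc1ccccc1
Why: Williamson etherification of both phenols with concurrent O-alkylation of the carboxylate; the benzyl ester obtained is used directly as the acyl donor of step 3.

Step 3
Reactants: 2 1-(6-hydroxy-2,3,4-trimethoxyphenyl)ethan-1-one, 4 benzyl 3,5-bis(benzyloxy)-4-methoxybenzoate
Product: 5 1-[3,5-bis(benzyloxy)-4-methoxyphenyl]-3-(6-hydroxy-2,3,4-trimethoxyphenyl)propane-1,3-dione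
Conditions: LiN(SiMe3)2 (3.5 equiv), THF, −78 °C → 50 °C; then aq. HCl
Reagents that add atoms: none
Why: Crossed Claisen condensation of the phenoxide–enolate dianion of the o-hydroxyacetophenone with a non-enolisable aryl ester; the third equivalent of base deprotonates the 1,3-diketone and pulls the equilibrium to the product.

Step 4
Reactants: 5 1-[3,5-bis(benzyloxy)-4-methoxyphenyl]-3-(6-hydroxy-2,3,4-trimethoxyphenyl)propane-1,3-dione
Product: 6 2-[3,5-bis(benzyloxy)-4-methoxyphenyl]-5,6,7-trimethoxy-4H-chromen-4-one
Conditions: TsOH·H2O (0.2 equiv), toluene, 110 °C, Dean–Stark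
Reagents that add atoms: none
Why: Acid-catalysed cyclodehydration of an o-hydroxyaryl 1,3-diketone, the closing stage of the Baker–Venkataraman flavone synthesis: the phenol adds to the distal carbonyl (6-exo-trig) and the hemiketal loses water; benzyl and methyl ethers are inert to catalytic sulfonic acid.

Step 5
Reactants: 6 2-[3,5-bis(benzyloxy)-4-methoxyphenyl]-5,6,7-trimethoxy-4H-chromen-4-one
Product: 7 2-(3,5-dihydroxy-4-methoxyphenyl)-5-hydroxy-6,7-dimethoxy-4H-chromen-4-one
Conditions: BCl3 (8 equiv), pentamethylbenzene (6 equiv), CH2Cl2, −78 °C → 0 °C; then H2O
Reagents that add atoms: none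
Why: Lewis-acid ether cleavage: BCl3 with a non-basic cation scavenger removes aryl benzyl ethers at low temperature, and on warming the boron chelate between the C4 carbonyl and the peri C5 oxygen directs demethylation to C5 alone, as in the known selective 5-O-demethylation of polymethoxyflavones. The scavenger keeps benzyl cations away from the nucleophilic C8.

Step 6
Reactants: 7 2-(3,5-dihydroxy-4-methoxyphenyl)-5-hydroxy-6,7-dimethoxy-4H-chromen-4-one
Product: 8 5-hydroxy-6,7-dimethoxy-2-[4-methoxy-3,5-bis(pivaloyloxy)phenyl]-4H-chromen-4-one
Conditions: PivCl (2.2 equiv), pyridine, CH2Cl2, 0 °C → rt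
Reagents that add atoms: pivaloyl chloride, CC(C)(C)C(=O)Cl
Why: Selective O-acylation of the two ring B phenols; the C5 hydroxyl is held in a six-membered hydrogen bond to the C4 carbonyl and flanked by the C6 methoxyl, so it resists a bulky acyl chloride, which is the usual selectivity of 5-hydroxyflavones.

Step 7
Reactants: 8 5-hydroxy-6,7-dimethoxy-2-[4-methoxy-3,5-bis(pivaloyloxy)phenyl]-4H-chromen-4-one
Product: 10 6,7,8,8-tetramethoxy-2-[4-methoxy-3,5-bis(pivaloyloxy)phenyl]-8H-chromene-4,5-dione, via 5-hydroxy-8-methoxyflavone bis(pivalate) 9 (not isolated)
Conditions: graphite anode, Pt cathode, divided cell, LiClO4 (0.1 M), 2,6-lutidine (4.5 equiv), MeOH/MeCN 3:1, 0 °C, constant current, ca. 4 F/mol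
Reagents that add atoms: methanol, CO
Why: Anodic para-methoxylation of a phenol, the known electrochemical route from para-unsubstituted phenols and 4-methoxyphenols to quinone monoketals in methanol. Ring A of 8 loses two electrons and the phenolic proton to give a phenoxonium ion with positive charge at C4a, C6 and C8; methanol adds at C8, the only position bearing hydrogen, and tautomerisation gives the 4-methoxyphenol 9. Phenol 9 is oxidised at a lower potential than 8 and reacts on at once: a second two-electron oxidation gives a C8 oxocarbenium ion that a second methanol converts into ketal 10. No ring is closed and no stereocentre arises, since C8 carries two identical methoxyls. Selectivity between the rings rests on the pivalates, which make ring B an electron-poor aryl diester, and on the vinylogous-ester character of the C2=C3 bond, so the phenol should be the only group oxidised in the working window. Ipso capture at the methoxyl-bearing C6 is the competing mode; C6 is flanked on both sides, its ketal can re-ionise in the lutidinium-buffered methanol, and only addition at C8 is made irreversible by aromatisation, so material should funnel to 9 and then to 10. The divided cell keeps 8 and 10 from the cathode, and the buffer takes up the four protons released so that neither the esters nor the ketal meet strong acid.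

Step 8
Reactants: 10 6,7,8,8-tetramethoxy-2-[4-methoxy-3,5-bis(pivaloyloxy)phenyl]-8H-chromene-4,5-dione
Product: 9 5-hydroxy-6,7,8-trimethoxy-2-[4-methoxy-3,5-bis(pivaloyloxy)phenyl]-4H-chromen-4-one
Conditions: Zn dust, AcOH/THF, 0 °C → rt
Reagents that add atoms: none
Why: Reductive aromatisation of a quinone monoketal: two-electron reduction gives a dienolate that expels one methoxyl from C8, leaving the 4-methoxyphenol. The cross-conjugated ene-dione is far easier to reduce than the flavone carbonyl, and the anhydrous acid gives no water for ketal hydrolysis.

Step 9
Reactants: 9 5-hydroxy-6,7,8-trimethoxy-2-[4-methoxy-3,5-bis(pivaloyloxy)phenyl]-4H-chromen-4-one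
Product: 11 Gardenin E, 2-(3,5-dihydroxy-4-methoxyphenyl)-5-hydroxy-6,7,8-trimethoxy-4H-chromen-4-one
Conditions: K2CO3 (4 equiv), MeOH/THF, rt, N2; then dilute HCl
Reagents that add atoms: none
Why: Base-mediated transesterification (methanolysis) of aryl pivalates, which are activated phenolic esters; methyl ethers and the pyranone are untouched at room temperature, and exclusion of air protects the phenoxides.

## Compound list

1 | 3,4,5-trimethoxyphenol | COc1cc(O)cc(OC)c1OC | starting material
2 | 1-(6-hydroxy-2,3,4-trimethoxyphenyl)ethan-1-one | CC(=O)c1c(O)cc(OC)c(OC)c1OC | intermediate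
3 | 3,5-dihydroxy-4-methoxybenzoic acid | COc1c(O)cc(C(=O)O)cc1O | starting material
4 | benzyl 3,5-bis(benzyloxy)-4-methoxybenzoate | COc1c(OCc2ccccc2)cc(C(=O)OCc2ccccc2)cc1OCc1ccccc1 | intermediate
5 | 1-[3,5-bis(benzyloxy)-4-methoxyphenyl]-3-(6-hydroxy-2,3,4-trimethoxyphenyl)propane-1,3-dione | COc1cc(O)c(C(=O)CC(=O)c2cc(OCc3ccccc3)c(OC)c(OCc3ccccc3)c2)c(OC)c1OC | intermediate
6 | 2-[3,5-bis(benzyloxy)-4-methoxyphenyl]-5,6,7-trimethoxy-4H-chromen-4-one | COc1cc2oc(-c3cc(OCc4ccccc4)c(OC)c(OCc4ccccc4)c3)cc(=O)c2c(OC)c1OC | intermediate
7 | 2-(3,5-dihydroxy-4-methoxyphenyl)-5-hydroxy-6,7-dimethoxy-4H-chromen-4-one | COc1cc2oc(-c3cc(O)c(OC)c(O)c3)cc(=O)c2c(O)c1OC | intermediate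
8 | 5-hydroxy-6,7-dimethoxy-2-[4-methoxy-3,5-bis(pivaloyloxy)phenyl]-4H-chromen-4-one | COc1cc2oc(-c3cc(OC(=O)C(C)(C)C)c(OC)c(OC(=O)C(C)(C)C)c3)cc(=O)c2c(O)c1OC | intermediate
9 | 5-hydroxy-6,7,8-trimethoxy-2-[4-methoxy-3,5-bis(pivaloyloxy)phenyl]-4H-chromen-4-one | COc1c(OC)c(O)c2c(=O)cc(-c3cc(OC(=O)C(C)(C)C)c(OC)c(OC(=O)C(C)(C)C)c3)oc2c1OC | intermediate
10 | 6,7,8,8-tetramethoxy-2-[4-methoxy-3,5-bis(pivaloyloxy)phenyl]-8H-chromene-4,5-dione | COC1=C(OC)C(OC)(OC)C2=C(C1=O)C(=O)C=C(O2)c1cc(OC(=O)C(C)(C)C)c(OC)c(OC(=O)C(C)(C)C)c1 | intermediate
11 | Gardenin E, 2-(3,5-dihydroxy-4-methoxyphenyl)-5-hydroxy-6,7,8-trimethoxy-4H-chromen-4-one | COc1c(O)cc(-c2cc(=O)c3c(O)c(OC)c(OC)c(OC)c3o2)cc1O | target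

## Step count and least certain steps

Total steps: 9. Longest linear sequence: 8 steps (from 1 through steps 1 and 3–9, or equally from 3 through steps 2–9).

**Step 7 (key step).** The C5 phenol is hydrogen-bonded to the C4 carbonyl and sits on an acyl-substituted ring, so it may be oxidised only near the potential at which the C2=C3 bond or the electrolyte begins to react. Methanol may also be captured ipso at C6 instead of at C8, phenoxy radical coupling may passivate the anode, and conjugate addition of methanol to the electrophilic ene-dione may consume the ketal once it has formed. A hypervalent iodine oxidant in the same solvent would first be tried as a variation leading to the same ketal 10.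

The fallback leaves the oxidative disconnection and sets out from 8. Electrophilic bromination with N-bromosuccinimide in DMF at the only free, doubly activated position should give 8-bromo-5-hydroxy-6,7-dimethoxy-2-[4-methoxy-3,5-bis(pivaloyloxy)phenyl]-4H-chromen-4-one F1. Copper-mediated (Ullmann-type) methoxylation with NaOMe and catalytic CuBr in MeOH/DMF at about 110 °C under N2, known for 8-haloflavones, then replaces bromide by methoxide and cleaves both pivalates in the same operation. The route is rejoined at 11.

**Step 5.** The Lewis acid may go beyond the peri ether and also cleave a crowded central methyl ether (C6 or C4′) once the neighbouring oxygens are boron-bound. Benzyl cations may alkylate C8 if scavenging is incomplete.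

The fallback separates the two deprotections and sets out from 6. Hydrogenolysis (H2, Pd/C, EtOAc/THF) should give 2-(3,5-dihydroxy-4-methoxyphenyl)-5,6,7-trimethoxy-4H-chromen-4-one F2. Pivaloylation (PivCl, pyridine) gives 5,6,7-trimethoxy-2-[4-methoxy-3,5-bis(pivaloyloxy)phenyl]-4H-chromen-4-one F3. A small excess of BCl3 (CH2Cl2, −20 → 0 °C) then removes only the chelation-activated C5 methyl group, now that the ring B oxygens are acylated and non-coordinating. The route is rejoined at 8.

**Step 3.** Acyl transfer from an electron-rich benzoate ester to the hindered dianion may be slow, and proton transfer from the product diketone may stall the reaction at partial conversion.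

The fallback is the stepwise Baker–Venkataraman sequence and sets out from 4. Saponification (NaOH, MeOH/THF/H2O, then HCl) gives 3,5-bis(benzyloxy)-4-methoxybenzoic acid F4. Oxalyl chloride with catalytic DMF gives 3,5-bis(benzyloxy)-4-methoxybenzoyl chloride F5. O-Acylation of 2 in pyridine gives 2-acetyl-3,4,5-trimethoxyphenyl 3,5-bis(benzyloxy)-4-methoxybenzoate F6. Intramolecular acyl shift with KOH in pyridine at 50 °C should then deliver 5, where the route is rejoined.

**Step 8.** Acid-promoted loss of methanol and hydrolysis of the ketal by adventitious water may outrun electron transfer, so that reduction ends at the hydroquinone and the C8 methyl group is lost. Prolonged contact with the metal may also reduce the pyranone.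

The fallback accepts the hydroquinone and sets out from 10. Deliberate hydrolysis (aqueous AcOH/THF) gives 6,7-dimethoxy-2-[4-methoxy-3,5-bis(pivaloyloxy)phenyl]-4H-chromene-4,5,8-trione F7. Reduction with Na2S2O4 (EtOAc/H2O) gives 5,8-dihydroxy-6,7-dimethoxy-2-[4-methoxy-3,5-bis(pivaloyloxy)phenyl]-4H-chromen-4-one F8. Methylation of the non-chelated C8 hydroxyl (MeI, 1.1 equiv, K2CO3, acetone, rt) is the classical partial methylation of 5,8-dihydroxyflavones and rejoins the route at 9.

## Further compounds

F1 | step 7 | 8-bromo-5-hydroxy-6,7-dimethoxy-2-[4-methoxy-3,5-bis(pivaloyloxy)phenyl]-4H-chromen-4-one | COc1c(Br)c2oc(-c3cc(OC(=O)C(C)(C)C)c(OC)c(OC(=O)C(C)(C)C)c3)cc(=O)c2c(O)c1OC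
F2 | step 5 | 2-(3,5-dihydroxy-4-methoxyphenyl)-5,6,7-trimethoxy-4H-chromen-4-one | COc1cc2oc(-c3cc(O)c(OC)c(O)c3)cc(=O)c2c(OC)c1OC
F3 | step 5 | 5,6,7-trimethoxy-2-[4-methoxy-3,5-bis(pivaloyloxy)phenyl]-4H-chromen-4-one | COc1cc2oc(-c3cc(OC(=O)C(C)(C)C)c(OC)c(OC(=O)C(C)(C)C)c3)cc(=O)c2c(OC)c1OC
F4 | step 3 | 3,5-bis(benzyloxy)-4-methoxybenzoic acid | COc1c(OCc2ccccc2)cc(C(=O)O)cc1OCc1ccccc1
F5 | step 3 | 3,5-bis(benzyloxy)-4-methoxybenzoyl chloride | COc1c(OCc2ccccc2)cc(C(=O)Cl)cc1OCc1ccccc1
F6 | step 3 | 2-acetyl-3,4,5-trimethoxyphenyl 3,5-bis(benzyloxy)-4-methoxybenzoate | CC(=O)c1c(OC(=O)c2cc(OCc3ccccc3)c(OC)c(OCc3ccccc3)c2)cc(OC)c(OC)c1OC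
F7 | step 8 | 6,7-dimethoxy-2-[4-methoxy-3,5-bis(pivaloyloxy)phenyl]-4H-chromene-4,5,8-trione | COC1=C(OC)C(=O)C2=C(C1=O)C(=O)C=C(O2)c1cc(OC(=O)C(C)(C)C)c(OC)c(OC(=O)C(C)(C)C)c1
F8 | step 8 | 5,8-dihydroxy-6,7-dimethoxy-2-[4-methoxy-3,5-bis(pivaloyloxy)phenyl]-4H-chromen-4-one | COc1c(OC)c(O)c2c(=O)cc(-c3cc(OC(=O)C(C)(C)C)c(OC)c(OC(=O)C(C)(C)C)c3)oc2c1O
A1 | alternative 1 | 2-iodo-4,5,6-trimethoxybenzene-1,3-diol | COc1c(O)c(I)c(O)c(OC)c1OC
A2 | alternative 1 | 1,3-bis(benzyloxy)-5-ethynyl-2-methoxybenzene | COc1c(OCc2ccccc2)cc(C#C)cc1OCc1ccccc1
A3 | alternative 1 | 2-[3,5-bis(benzyloxy)-4-methoxyphenyl]-5-hydroxy-6,7,8-trimethoxy-4H-chromen-4-one | COc1c(OCc2ccccc2)cc(-c2cc(=O)c3c(O)c(OC)c(OC)c(OC)c3o2)cc1OCc1ccccc1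
A4 | alternative 2 | 4-hydroxy-2,3-dimethoxy-4-{6-[3,5-bis(benzyloxy)-4-methoxyphenyl]-4-oxo-4H-pyran-3-yl}cyclobut-2-en-1-one | COC1=C(OC)C(O)(C1=O)c1coc(-c2cc(OCc3ccccc3)c(OC)c(OCc3ccccc3)c2)cc1=O
A5 | alternative 2 | 2-[3,5-bis(benzyloxy)-4-methoxyphenyl]-5,8-dihydroxy-6,7-dimethoxy-4H-chromen-4-one | COc1c(O)c2oc(-c3cc(OCc4ccccc4)c(OC)c(OCc4ccccc4)c3)cc(=O)c2c(O)c1OC
A6 | alternative 3 | 2,3,4,5-tetramethoxy-6-(trimethylsilyl)phenyl trifluoromethanesulfonate | COc1c(OC)c(OC)c(OS(=O)(=O)C(F)(F)F)c([Si](C)(C)C)c1OC
A7 | alternative 3 | 3-[3,5-bis(benzyloxy)-4-methoxyphenyl]prop-2-ynoic acid | COc1c(OCc2ccccc2)cc(C#CC(=O)O)cc1OCc1ccccc1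
A8 | alternative 3 | 2-[3,5-bis(benzyloxy)-4-methoxyphenyl]-5,6,7,8-tetramethoxy-4H-chromen-4-one | COc1c(OC)c(OC)c2c(=O)cc(-c3cc(OCc4ccccc4)c(OC)c(OCc4ccccc4)c3)oc2c1OC
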